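**Retrosynthetic overview**

1. Pilosanol B is taken back to its hepta-O-benzyl ether; all seven benzyl ethers are removed together in the last step.
2. Ring C is opened at O1–C8a. The strategy rests on this feature: O1 joins the benzylic carbon C2 to C8a, and C8a is the ring A carbon lying between C4a and the bridge-bearing C8, with O5 and O7 meta to it. A bromine at that carbon, the bromine of 5-bromoresorcinol, therefore fixes the whole ring A pattern and is the handle for a copper-catalysed aryl C–O coupling with the C2 hydroxyl.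
3. The open-chain anti-1,2-diol 3-benzyl ether comes from an α-benzyloxy aryl ketone by chelation-controlled reduction (sets C2). The ketone comes from a Weinreb amide and the ring B Grignard reagent (C2–C1′), and the amide from an oxazolidinone glycolate alkylated by a ring A benzylic bromide (C3–C4, sets C3).
4. The C8–CH2–ring D bridge comes from Friedel–Crafts benzylation of the ring D acylphloroglucinol (one free ring carbon, made from 2-methylphloroglucinol) by a ring A benzylic alcohol. Both carbon substituents of ring A are introduced by Vilsmeier formylations ortho to bromine.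
5. Ring order: rings A, B and D are bought as benzene rings; ring C is the only ring formed, in step 18, one step before the end.

Key step: step 18

Assumption: in the double O-protection of the 2,4,6-trihydroxy-3-methylphenyl ketone, the hydroxyl between the methyl and the acyl group (hydrogen-bonded to the ketone and the more hindered ortho hydroxyl) is taken to stay free.

Short names: Bn = benzyl. "Ring D benzyl" = 2,6-bis(benzyloxy)-4-methoxy-3-methyl-5-(2-methylpropanoyl)benzyl. Flavan numbering (O1, C2, C3, C4, C4a, C5 to C8, C8a) is used for rings A and C.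

**Route**

Step 1
Reactants: 1 5-bromoresorcinol
Product: 2 1,3-bis(benzyloxy)-5-bromobenzene
Conditions: BnBr, K2CO3, DMF, rt → 50 °C
Reagents that add atoms: benzyl bromide, BrCc1ccccc1
Why: Williamson ether synthesis on both phenols, to which the aryl bromide is inert.

Step 2
Reactants: 2 1,3-bis(benzyloxy)-5-bromobenzene
Product: 4 2-bromo-4,6-bis(benzyloxy)benzaldehyde, via aryl iminium chloride 3 (not isolated)
Conditions: POCl3, DMF, 0 → 75 °C; then H2O, rt
Reagents that add atoms: N,N-dimethylformamide, CN(C)C=O; water, O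
Why: Vilsmeier–Haack formylation should go to the carbon ortho to bromine, which is para to one benzyloxy group and ortho to the other, in preference to the shielded carbon between the two ether groups, and water then hydrolyses iminium salt 3 to the aldehyde.

Step 3
Reactants: 4 2-bromo-4,6-bis(benzyloxy)benzaldehyde
Product: 5 [2-bromo-4,6-bis(benzyloxy)phenyl]methanol
Conditions: NaBH4, THF/MeOH, 0 °C
Reagents that add atoms: none
Why: Borohydride reduction of the aldehyde, which leaves the aryl bromide and the benzyl ethers untouched.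

Step 4
Reactants: 6 2-methylphloroglucinol; 7 isobutyryl chloride (2-methylpropanoyl chloride)
Product: 8 2-methyl-1-(2,4,6-trihydroxy-3-methylphenyl)propan-1-one
Conditions: AlCl3, PhNO2, rt → 60 °C; then aq HCl
Reagents that add atoms: none
Why: Friedel–Crafts acylation at one of the two equivalent free ring carbons of the phloroglucinol, after which the ketone deactivates the ring against a second acylation.

Step 5
Reactants: 8 2-methyl-1-(2,4,6-trihydroxy-3-methylphenyl)propan-1-one
Product: 9 1-[2-hydroxy-4,6-bis(methoxymethoxy)-3-methylphenyl]-2-methylpropan-1-one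
Conditions: MeOCH2Cl (2.1 equiv), iPr2NEt, CH2Cl2, 0 °C
Reagents that add atoms: chloromethyl methyl ether, COCCl
Why: O-alkylation (acetal ether formation) should take the non-chelated 4-hydroxyl and then the less hindered 6-hydroxyl, while the 2-hydroxyl, hydrogen-bonded to the ketone and buttressed by the methyl group, stays free.

Step 6
Reactants: 9 1-[2-hydroxy-4,6-bis(methoxymethoxy)-3-methylphenyl]-2-methylpropan-1-one
Product: 10 1-[2-methoxy-4,6-bis(methoxymethoxy)-3-methylphenyl]-2-methylpropan-1-one
Conditions: MeI, K2CO3, DMF, 50 °C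
Reagents that add atoms: iodomethane, CI
Why: Williamson methylation of the remaining chelated phenol under forcing carbonate conditions, which the acetal ethers tolerate.

Step 7
Reactants: 10 1-[2-methoxy-4,6-bis(methoxymethoxy)-3-methylphenyl]-2-methylpropan-1-one
Product: 11 1-(4,6-dihydroxy-2-methoxy-3-methylphenyl)-2-methylpropan-1-one
Conditions: HCl (cat.), MeOH, 50 °C
Reagents that add atoms: none
Why: Acid-catalysed acetal exchange with methanol removes both methoxymethyl groups and leaves the aryl methyl ether and the ketone.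

Step 8
Reactants: 5 [2-bromo-4,6-bis(benzyloxy)phenyl]methanol; 11 1-(4,6-dihydroxy-2-methoxy-3-methylphenyl)-2-methylpropan-1-one
Product: 12 1-{3-[2-bromo-4,6-bis(benzyloxy)benzyl]-2,4-dihydroxy-6-methoxy-5-methylphenyl}-2-methylpropan-1-one
Conditions: BF3·OEt2 (0.2 equiv), CH2Cl2/1,4-dioxane, 0 °C, slow addition of 5 to 11 (1.5 equiv)
Reagents that add atoms: none
Why: Friedel–Crafts benzylation, in which the Lewis acid ionises the benzylic alcohol to a 2,4-dialkoxybenzyl cation that should be captured by the single free ring carbon of phloroglucinol 11, the most nucleophilic site present and held in excess, so that the bridge forms without a regiochemical choice on ring D.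

Step 9
Reactants: 12 1-{3-[2-bromo-4,6-bis(benzyloxy)benzyl]-2,4-dihydroxy-6-methoxy-5-methylphenyl}-2-methylpropan-1-one
Product: 13 1-{2,4-bis(benzyloxy)-3-[2-bromo-4,6-bis(benzyloxy)benzyl]-6-methoxy-5-methylphenyl}-2-methylpropan-1-one
Conditions: BnBr, K2CO3, Bu4NI (cat.), DMF, 60 °C
Reagents that add atoms: benzyl bromide, BrCc1ccccc1
Why: Williamson benzylation of both hindered ring D phenols, with O-alkylation expected on this fully substituted ring in a dipolar aprotic solvent.

Step 10
Reactants: 13 1-{2,4-bis(benzyloxy)-3-[2-bromo-4,6-bis(benzyloxy)benzyl]-6-methoxy-5-methylphenyl}-2-methylpropan-1-one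
Product: 15 2-bromo-4,6-bis(benzyloxy)-3-(ring D benzyl)benzaldehyde, via aryl iminium chloride 14 (not isolated)
Conditions: POCl3, DMF, 0 → 70 °C; then H2O, rt
Reagents that add atoms: N,N-dimethylformamide, CN(C)C=O; water, O
Why: A second Vilsmeier–Haack formylation should take the remaining ring A carbon ortho to bromine (para and ortho to the two benzyloxy groups) rather than the carbon between the ethers, ring D being fully substituted and its hindered isopropyl ketone inert to the chloroiminium reagent.

Step 11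
Reactants: 15 2-bromo-4,6-bis(benzyloxy)-3-(ring D benzyl)benzaldehyde
Product: 16 [2-bromo-4,6-bis(benzyloxy)-3-(ring D benzyl)phenyl]methanol
Conditions: NaBH4, THF/MeOH, 0 °C
Reagents that add atoms: none
Why: Borohydride reduction should be selective for the aldehyde, because the ring D ketone is shielded by two ortho ether groups and its isopropyl group.

Step 12
Reactants: 16 [2-bromo-4,6-bis(benzyloxy)-3-(ring D benzyl)phenyl]methanol
Product: 17 2-bromo-4,6-bis(benzyloxy)-3-(ring D benzyl)benzyl bromide
Conditions: PBr3, CH2Cl2, 0 °C; aq NaHCO3 wash, used crude at once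
Reagents that add atoms: phosphorus tribromide, BrP(Br)Br
Why: Conversion of the benzylic alcohol into the bromide through a phosphite ester and displacement by bromide, the labile electron-rich product being carried on without chromatography.

Step 13
Reactants: 18 (R)-4-benzyl-2-oxazolidinone; 19 benzyloxyacetyl chloride
Product: 21 (R)-4-benzyl-3-[(benzyloxy)acetyl]oxazolidin-2-one, via lithiated oxazolidinone 20 (not isolated)
Conditions: n-BuLi, THF, −78 °C; then 19, −78 → 0 °C
Reagents that add atoms: none
Why: N-acylation of the lithium salt of the oxazolidinone by the acid chloride.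

Step 14
Reactants: 21 (R)-4-benzyl-3-[(benzyloxy)acetyl]oxazolidin-2-one; 17 2-bromo-4,6-bis(benzyloxy)-3-(ring D benzyl)benzyl bromide
Product: 23 (R)-4-benzyl-3-{(S)-2-(benzyloxy)-3-[2-bromo-4,6-bis(benzyloxy)-3-(ring D benzyl)phenyl]propanoyl}oxazolidin-2-one, via sodium Z-enolate 22 (not isolated)
Conditions: 21 (2 equiv), NaN(SiMe3)2, THF, −78 °C; then 17, −78 → −45 °C
Reagents that add atoms: none
Why: Evans asymmetric alkylation, in which the chelated sodium (Z)-enolate 22 is attacked by the benzylic bromide on the face opposite the 4-benzyl group of the (R)-auxiliary, which forms C3–C4 and should set C3 as S.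

Step 15
Reactants: 23 (R)-4-benzyl-3-{(S)-2-(benzyloxy)-3-[2-bromo-4,6-bis(benzyloxy)-3-(ring D benzyl)phenyl]propanoyl}oxazolidin-2-one
Product: 24 (S)-2-(benzyloxy)-3-[2-bromo-4,6-bis(benzyloxy)-3-(ring D benzyl)phenyl]-N-methoxy-N-methylpropanamide
Conditions: MeNHOMe·HCl, AlMe3, CH2Cl2, −10 → 0 °C; then 0.5 M aq HCl
Reagents that add atoms: N,O-dimethylhydroxylamine hydrochloride, CNOC.Cl
Why: Weinreb transamination, in which the aluminium amide attacks the exocyclic imide carbonyl (activated by the α-benzyloxy group and by chelation of aluminium) and releases the auxiliary without touching the α-stereocentre.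

Step 16
Reactants: 24 (S)-2-(benzyloxy)-3-[2-bromo-4,6-bis(benzyloxy)-3-(ring D benzyl)phenyl]-N-methoxy-N-methylpropanamide; 25 4-bromo-1,2-bis(benzyloxy)benzene
Product: 28 (S)-2-(benzyloxy)-1-[3,4-bis(benzyloxy)phenyl]-3-[2-bromo-4,6-bis(benzyloxy)-3-(ring D benzyl)phenyl]propan-1-one, via arylmagnesium bromide 26 (not isolated), via magnesium hemiaminal 27 (not isolated)
Conditions: 25, Mg, THF, reflux; then 24, THF, −20 → 0 °C; then cold 1 M aq HCl
Reagents that add atoms: none
Why: Weinreb ketone synthesis, in which Grignard reagent 26 adds once to the amide to give the chelated adduct 27 that collapses to the ketone only on work-up, while the doubly ortho-substituted ring D isopropyl ketone and the ring A bromide should not react at this temperature.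

Step 17
Reactants: 28 (S)-2-(benzyloxy)-1-[3,4-bis(benzyloxy)phenyl]-3-[2-bromo-4,6-bis(benzyloxy)-3-(ring D benzyl)phenyl]propan-1-one
Product: 29 (1R,2S)-2-(benzyloxy)-1-[3,4-bis(benzyloxy)phenyl]-3-[2-bromo-4,6-bis(benzyloxy)-3-(ring D benzyl)phenyl]propan-1-ol
Conditions: Zn(BH4)2, Et2O/CH2Cl2, −78 → −30 °C
Reagents that add atoms: none
Why: Chelation-controlled reduction (Cram chelate model), in which zinc bridges the ketone oxygen and the α-benzyloxy oxygen and hydride adds to the carbonyl face opposite the C4 benzylic substituent, which should set C2 as R, anti to the C3 ether, and leave the hindered ring D ketone alone.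

Step 18
Reactants: 29 (1R,2S)-2-(benzyloxy)-1-[3,4-bis(benzyloxy)phenyl]-3-[2-bromo-4,6-bis(benzyloxy)-3-(ring D benzyl)phenyl]propan-1-ol
Product: 30 (2R,3S)-3,5,7-tris(benzyloxy)-2-[3,4-bis(benzyloxy)phenyl]-8-(ring D benzyl)-3,4-dihydro-2H-chromene
Conditions: CuI (20 mol%), 3,4,7,8-tetramethyl-1,10-phenanthroline (40 mol%), Cs2CO3, degassed toluene, 110 °C, argon
Reagents that add atoms: none
Why: Cs2CO3 deprotonates the C2 hydroxyl and the alkoxide binds to the phenanthroline-ligated CuI (monovalent copper), the C8a–Br bond then adds oxidatively and reductive elimination forms O1–C8a; the closest known reaction type is the Ullmann-type copper-catalysed intramolecular O-arylation of alcohols by aryl halides that gives chromans. Ring C closes as a six-membered cyclic ether by attack of the C2 oxygen on the ipso carbon C8a, through a seven-membered copper-containing ring. No stereocentre is formed and neither the C2–O nor the C3–O bond is broken, so the anti relationship of 29 should appear unchanged as the 2,3-trans ring. The step needs closure through the C2 oxygen only, which is secured because the C3 oxygen is a benzyl ether (no five-membered dihydrobenzofuran) and every phenol of rings A and D is a benzyl ether (no xanthene across the bridge). Regiochemistry is not in question, since the only halogen sits at C8a between C4a and C8. The weak point is oxidative addition at a doubly ortho-substituted, electron-rich bromide, which the intramolecular placement of the alkoxide is expected to offset.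

Step 19
Reactants: 30 (2R,3S)-3,5,7-tris(benzyloxy)-2-[3,4-bis(benzyloxy)phenyl]-8-(ring D benzyl)-3,4-dihydro-2H-chromene
Product: 31 pilosanol B
Conditions: H2 (1 atm), Pd(OH)2/C, THF/MeOH, rt
Reagents that add atoms: none
Why: Catalytic hydrogenolysis should cleave the seven O-benzyl ethers, while the cyclic benzylic ether O1–C2, the diarylmethane bridge and the hindered aryl ketone are expected to survive these neutral conditions, as they do in flavan-3-ols.

**Compound list**

1 | 5-bromoresorcinol | Oc1cc(O)cc(Br)c1 | starting material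
2 | 1,3-bis(benzyloxy)-5-bromobenzene | Brc1cc(OCc2ccccc2)cc(OCc2ccccc2)c1 | intermediate
3 | N-[2-bromo-4,6-bis(benzyloxy)benzylidene]-N-methylmethanaminium chloride | C[N+](C)=Cc1c(Br)cc(OCc2ccccc2)cc1OCc1ccccc1.[Cl-] | intermediate (not isolated)
4 | 2-bromo-4,6-bis(benzyloxy)benzaldehyde | O=Cc1c(Br)cc(OCc2ccccc2)cc1OCc1ccccc1 | intermediate
5 | [2-bromo-4,6-bis(benzyloxy)phenyl]methanol | OCc1c(Br)cc(OCc2ccccc2)cc1OCc1ccccc1 | intermediate
6 | 2-methylphloroglucinol | Cc1c(O)cc(O)cc1O | starting material
7 | isobutyryl chloride | CC(C)C(Cl)=O | starting material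
8 | 2-methyl-1-(2,4,6-trihydroxy-3-methylphenyl)propan-1-one | CC(C)C(=O)c1c(O)cc(O)c(C)c1O | intermediate
9 | 1-[2-hydroxy-4,6-bis(methoxymethoxy)-3-methylphenyl]-2-methylpropan-1-one | CC(C)C(=O)c1c(OCOC)cc(OCOC)c(C)c1O | intermediate
10 | 1-[2-methoxy-4,6-bis(methoxymethoxy)-3-methylphenyl]-2-methylpropan-1-one | CC(C)C(=O)c1c(OCOC)cc(OCOC)c(C)c1OC | intermediate
11 | 1-(4,6-dihydroxy-2-methoxy-3-methylphenyl)-2-methylpropan-1-one | CC(C)C(=O)c1c(O)cc(O)c(C)c1OC | intermediate
12 | 1-{3-[2-bromo-4,6-bis(benzyloxy)benzyl]-2,4-dihydroxy-6-methoxy-5-methylphenyl}-2-methylpropan-1-one | CC(C)C(=O)c1c(O)c(Cc2c(Br)cc(OCc3ccccc3)cc2OCc2ccccc2)c(O)c(C)c1OC | intermediate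
13 | 1-{2,4-bis(benzyloxy)-3-[2-bromo-4,6-bis(benzyloxy)benzyl]-6-methoxy-5-methylphenyl}-2-methylpropan-1-one | CC(C)C(=O)c1c(OCc2ccccc2)c(Cc2c(Br)cc(OCc3ccccc3)cc2OCc2ccccc2)c(OCc2ccccc2)c(C)c1OC | intermediate
14 | N-[2-bromo-4,6-bis(benzyloxy)-3-(ring D benzyl)benzylidene]-N-methylmethanaminium chloride | C[N+](C)=Cc1c(OCc2ccccc2)cc(OCc2ccccc2)c(Cc2c(OCc3ccccc3)c(C)c(OC)c(C(=O)C(C)C)c2OCc2ccccc2)c1Br.[Cl-] | intermediate (not isolated)
15 | 2-bromo-4,6-bis(benzyloxy)-3-(ring D benzyl)benzaldehyde | O=Cc1c(OCc2ccccc2)cc(OCc2ccccc2)c(Cc2c(OCc3ccccc3)c(C)c(OC)c(C(=O)C(C)C)c2OCc2ccccc2)c1Br | intermediate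
16 | [2-bromo-4,6-bis(benzyloxy)-3-(ring D benzyl)phenyl]methanol | OCc1c(OCc2ccccc2)cc(OCc2ccccc2)c(Cc2c(OCc3ccccc3)c(C)c(OC)c(C(=O)C(C)C)c2OCc2ccccc2)c1Br | intermediate
17 | 2-bromo-4,6-bis(benzyloxy)-3-(ring D benzyl)benzyl bromide | BrCc1c(OCc2ccccc2)cc(OCc2ccccc2)c(Cc2c(OCc3ccccc3)c(C)c(OC)c(C(=O)C(C)C)c2OCc2ccccc2)c1Br | intermediate
18 | (R)-4-benzyl-2-oxazolidinone | O=C1N[C@H](Cc2ccccc2)CO1 | starting material
19 | benzyloxyacetyl chloride | O=C(Cl)COCc1ccccc1 | starting material
20 | lithium salt (N-lithiated) of (R)-4-benzyl-2-oxazolidinone | [Li+].O=C1[N-][C@H](Cc2ccccc2)CO1 | intermediate (not isolated)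
21 | (R)-4-benzyl-3-[(benzyloxy)acetyl]oxazolidin-2-one | O=C(COCc1ccccc1)N1[C@H](Cc2ccccc2)COC1=O | intermediate
22 | sodium (Z)-enolate of 21 | [Na+].[O-]/C(=C\OCc1ccccc1)N1[C@H](Cc2ccccc2)COC1=O | intermediate (not isolated)
23 | (R)-4-benzyl-3-{(S)-2-(benzyloxy)-3-[2-bromo-4,6-bis(benzyloxy)-3-(ring D benzyl)phenyl]propanoyl}oxazolidin-2-one | O=C(N1[C@H](Cc2ccccc2)COC1=O)[C@@H](OCc1ccccc1)Cc1c(OCc2ccccc2)cc(OCc2ccccc2)c(Cc2c(OCc3ccccc3)c(C)c(OC)c(C(=O)C(C)C)c2OCc2ccccc2)c1Br | intermediate
24 | (S)-2-(benzyloxy)-3-[2-bromo-4,6-bis(benzyloxy)-3-(ring D benzyl)phenyl]-N-methoxy-N-methylpropanamide | CON(C)C(=O)[C@@H](OCc1ccccc1)Cc1c(OCc2ccccc2)cc(OCc2ccccc2)c(Cc2c(OCc3ccccc3)c(C)c(OC)c(C(=O)C(C)C)c2OCc2ccccc2)c1Br | intermediate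
25 | 4-bromo-1,2-bis(benzyloxy)benzene | Brc1ccc(OCc2ccccc2)c(OCc2ccccc2)c1 | starting material
26 | [3,4-bis(benzyloxy)phenyl]magnesium bromide | Br[Mg]c1ccc(OCc2ccccc2)c(OCc2ccccc2)c1 | intermediate (not isolated)
27 | bromomagnesium salt of the tetrahedral N-methoxy-N-methyl hemiaminal from 26 and 24 (hemiaminal carbon not defined, C3 centre S) | CON(C)C(O[Mg]Br)(c1ccc(OCc2ccccc2)c(OCc2ccccc2)c1)[C@@H](OCc1ccccc1)Cc1c(OCc2ccccc2)cc(OCc2ccccc2)c(Cc2c(OCc3ccccc3)c(C)c(OC)c(C(=O)C(C)C)c2OCc2ccccc2)c1Br | intermediate (not isolated)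
28 | (S)-2-(benzyloxy)-1-[3,4-bis(benzyloxy)phenyl]-3-[2-bromo-4,6-bis(benzyloxy)-3-(ring D benzyl)phenyl]propan-1-one | O=C(c1ccc(OCc2ccccc2)c(OCc2ccccc2)c1)[C@@H](OCc1ccccc1)Cc1c(OCc2ccccc2)cc(OCc2ccccc2)c(Cc2c(OCc3ccccc3)c(C)c(OC)c(C(=O)C(C)C)c2OCc2ccccc2)c1Br | intermediate
29 | (1R,2S)-2-(benzyloxy)-1-[3,4-bis(benzyloxy)phenyl]-3-[2-bromo-4,6-bis(benzyloxy)-3-(ring D benzyl)phenyl]propan-1-ol | O[C@H](c1ccc(OCc2ccccc2)c(OCc2ccccc2)c1)[C@@H](OCc1ccccc1)Cc1c(OCc2ccccc2)cc(OCc2ccccc2)c(Cc2c(OCc3ccccc3)c(C)c(OC)c(C(=O)C(C)C)c2OCc2ccccc2)c1Br | intermediate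
30 | (2R,3S)-3,5,7-tris(benzyloxy)-2-[3,4-bis(benzyloxy)phenyl]-8-(ring D benzyl)-3,4-dihydro-2H-chromene (hepta-O-benzyl pilosanol B) | CC(C)C(=O)c1c(OC)c(C)c(OCc2ccccc2)c(Cc2c(OCc3ccccc3)cc(OCc3ccccc3)c3c2O[C@H](c2ccc(OCc4ccccc4)c(OCc4ccccc4)c2)[C@@H](OCc2ccccc2)C3)c1OCc1ccccc1 | intermediate
31 | pilosanol B, 1-[3-{[(2R,3S)-2-(3,4-dihydroxyphenyl)-3,5,7-trihydroxy-3,4-dihydro-2H-chromen-8-yl]methyl}-2,4-dihydroxy-6-methoxy-5-methylphenyl]-2-methylpropan-1-one | COc1c(C)c(O)c(Cc2c(O)cc(O)c3c2O[C@H](c2ccc(O)c(O)c2)[C@@H](O)C3)c(O)c1C(=O)C(C)C | target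

**Totals**

Total step count: 19.
Longest linear sequence: 15 steps (6 to 31 through steps 4 to 12 and 14 to 19).

**Three steps most likely to fail**

1. Step 18. What may go wrong: oxidative addition of copper into the doubly ortho-substituted, electron-rich C8a–Br bond may be slower than protodebromination or oxidation of the benzylic alkoxide, so that ring C does not close. The fallback sets out from 29 and comes back at 30. The bromide is first exchanged for a hydroxyl by palladium-catalysed hydroxylation (the zerovalent palladium source Pd2(dba)3, 2-di-tert-butylphosphino-2′,4′,6′-triisopropylbiphenyl, KOH, dioxane/H2O, 100 °C), which should give the C8a phenol F1. Ring C is then closed from the other end: catalytic BF3·OEt2 in CH2Cl2 at −40 °C ionises the C2 benzylic hydroxyl, and the phenol oxygen captures the catechol-stabilised cation (SN1 cyclodehydration forming O1–C2). This closure should be reversible under the acid and favour the 2,3-trans ether 30, in which the aryl and the C3 benzyloxy group are both pseudo-equatorial; C3 is not involved.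

2. Step 8. What may go wrong: self-alkylation, in which the benzylic cation from 5 attacks the resorcinol ring of another molecule of 5 or of the product faster than ring D and gives oligomers. The fallback sets out from 5 and comes back at 12. Alcohol 5 is converted with PBr3 (CH2Cl2, 0 °C) into 2-bromo-4,6-bis(benzyloxy)benzyl bromide F2. F2 is added to the monosodium phenolate of 11 (NaH, toluene, rt → 60 °C). Alkylation of a phenolate in a non-polar medium goes by SN2 to the ring carbon ortho to the oxygen, here the only free one, without a free cation, and should give 12.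

3. Step 14. What may go wrong: ionisation and decomposition of the electron-rich benzylic bromide, or decay of the glycolate enolate before it is alkylated, so that conversion stays low. The fallback sets out from 15 and comes back at 24; it makes the C3–C4 bond by an aldol addition. (S)-4-Benzyl-2-oxazolidinone (O=C1N[C@@H](Cc2ccccc2)CO1) is acylated with 19 as in step 13 to (S)-4-benzyl-3-[(benzyloxy)acetyl]oxazolidin-2-one F3. Its dibutylboron enolate (Bu2BOTf, Et3N, CH2Cl2, −78 → 0 °C) adds to aldehyde 15 and should give the Evans syn aldol adduct F4. The benzylic hydroxyl of F4 is removed by ionic hydrogenation (Et3SiH, CF3CO2H, CH2Cl2, 0 °C) to give the deoxygenated imide F5, which carries the same (S) centre as 23 on the enantiomeric auxiliary. Transamination as in step 15 then gives 24. The boron aldol uses the enolate face opposite to that of the alkylation, hence the change of auxiliary enantiomer.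

**Further compounds**

F1 | step 18 | (1R,2S)-2-(benzyloxy)-1-[3,4-bis(benzyloxy)phenyl]-3-[4,6-bis(benzyloxy)-2-hydroxy-3-(ring D benzyl)phenyl]propan-1-ol | O[C@H](c1ccc(OCc2ccccc2)c(OCc2ccccc2)c1)[C@@H](OCc1ccccc1)Cc1c(OCc2ccccc2)cc(OCc2ccccc2)c(Cc2c(OCc3ccccc3)c(C)c(OC)c(C(=O)C(C)C)c2OCc2ccccc2)c1O
F2 | step 8 | 2-bromo-4,6-bis(benzyloxy)benzyl bromide | BrCc1c(Br)cc(OCc2ccccc2)cc1OCc1ccccc1
F3 | step 14 | (S)-4-benzyl-3-[(benzyloxy)acetyl]oxazolidin-2-one | O=C(COCc1ccccc1)N1[C@@H](Cc2ccccc2)COC1=O
F4 | step 14 | (S)-4-benzyl-3-{(2S,3R)-2-(benzyloxy)-3-[2-bromo-4,6-bis(benzyloxy)-3-(ring D benzyl)phenyl]-3-hydroxypropanoyl}oxazolidin-2-one | O=C(N1[C@@H](Cc2ccccc2)COC1=O)[C@@H](OCc1ccccc1)[C@H](O)c1c(OCc2ccccc2)cc(OCc2ccccc2)c(Cc2c(OCc3ccccc3)c(C)c(OC)c(C(=O)C(C)C)c2OCc2ccccc2)c1Br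
F5 | step 14 | (S)-4-benzyl-3-{(S)-2-(benzyloxy)-3-[2-bromo-4,6-bis(benzyloxy)-3-(ring D benzyl)phenyl]propanoyl}oxazolidin-2-one | O=C(N1[C@@H](Cc2ccccc2)COC1=O)[C@@H](OCc1ccccc1)Cc1c(OCc2ccccc2)cc(OCc2ccccc2)c(Cc2c(OCc3ccccc3)c(C)c(OC)c(C(=O)C(C)C)c2OCc2ccccc2)c1Br
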